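**Retrosynthetic overview**
1. Target 25 ⇐ ketone 24 ⇐ C-6 epimeric alcohol 23 (oxidation, then hydride from the convex face).
2. 23 ⇐ acyclic epoxy-polyene 22 in one cation–olefin cascade: epoxide opening closes ring A, the allylsilane closes ring B and leaves the exocyclic methylene; the (Z)-trisubstituted olefin is what makes the ring fusion cis.
3. 22 ⇐ Negishi sp3–sp2 union of epoxy alkylzinc 21 (fragment A, from bromide 9) with (Z)-vinyl iodide 20 (fragment B).
4. 9 ⇐ methyl pent-4-ynoate (methylalumination, oxirane, Shi epoxidation); 20 ⇐ pent-4-yn-1-ol (silylmethylcupration, iodo-olefination) + dimethyl 3-oxopentanedioate (pyranone).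
5. Ring order: pyranone (steps 11–12), then rings A and B together (step 14).

Assumption: the SMILES is read literally, i.e. a cis-fused decalin (4a-H and 8a-CH3 on the same face) with configuration 1S,4aR,5R,6S,8aS.

**Fragment A**

Step 1
Reactants: 1 methyl pent-4-ynoate
Product: 3 2-methylhex-5-yn-2-ol, via hex-5-yn-2-one 2 (not isolated)
Conditions: MeMgBr (2.6 equiv), THF, −20 → 0 °C; H2O
Reagents that add atoms: methylmagnesium bromide, C[Mg]Br
Why: Double Grignard addition to the ester gives the tertiary carbinol because ketone 2 is more electrophilic than 1, and the alkyne C–H is not metalated at this temperature.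

Step 2
Reactants: 3 2-methylhex-5-yn-2-ol
Product: 6 (3E)-4,7-dimethyloct-3-ene-1,7-diol, via alkenylalane 4 (not isolated), via lithium alkenylaluminate 5 (not isolated)
Conditions: Me3Al (3.2 equiv), Cp2ZrCl2 (0.3 equiv), CH2Cl2, 0 → 23 °C; then n-BuLi, THF/hexane, −78 °C; oxirane, −78 → 0 °C; aq. Rochelle salt
Reagents that add atoms: trimethylaluminium, C[Al](C)C; oxirane, C1CO1
Why: Negishi zirconium-catalysed carboalumination adds CH3 and Al syn across the terminal alkyne (CH3 to the internal carbon), and the derived aluminate opens oxirane with retention, so the (E)-trisubstituted olefin is fixed.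

Step 3
Reactants: 6 (3E)-4,7-dimethyloct-3-ene-1,7-diol
Product: 7 (5E)-8-bromo-2,5-dimethyloct-5-en-2-ol
Conditions: CBr4, PPh3, CH2Cl2, 0 °C
Reagents that add atoms: carbon tetrabromide, BrC(Br)(Br)Br
Why: Appel bromination is selective for the primary alcohol, the tertiary alcohol being inert at 0 °C.

Step 4
Reactants: 7 (5E)-8-bromo-2,5-dimethyloct-5-en-2-ol
Product: 8 (5E)-8-bromo-2,5-dimethyloct-5-en-2-yl formate
Conditions: HCO2Ac (3 equiv), pyridine, CH2Cl2, 0 → 23 °C
Reagents that add atoms: acetic formic anhydride, CC(=O)OC=O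
Why: Acyl transfer from the mixed anhydride delivers the formyl group to the tertiary alcohol (O-formylation); this is the target's own ester and it masks the hydroxyl that would otherwise open the later epoxide to a tetrahydrofuran.

Step 5
Reactants: 8 (5E)-8-bromo-2,5-dimethyloct-5-en-2-yl formate
Product: 9 4-[(2R,3R)-3-(2-bromoethyl)-2-methyloxiran-2-yl]-2-methylbutan-2-yl formate
Conditions: Shi ketone from D-fructose (0.5 equiv), Oxone (2KHSO5·KHSO4·K2SO4), NaHCO3, aq. Na2EDTA, MeCN, 0 °C, pH ≈ 8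
Reagents that add atoms: potassium peroxymonosulfate, [K+].[O-]S(=O)(=O)OO
Why: Shi asymmetric epoxidation (chiral dioxirane, spiro transition state) of the only olefin gives the (R,R)-epoxide from the (E)-trisubstituted alkene; near-neutral pH spares the formate and the alkyl bromide is inert to the dioxirane.

**Fragment B**

Step 6
Reactants: 10 pent-4-yn-1-ol
Product: 12 (2Z)-3-[(trimethylsilyl)methyl]hex-2-ene-1,6-diol, via alkenylcopper 11 (not isolated)
Conditions: Me3SiCH2MgCl (2.3 equiv), CuBr·SMe2 (1.2 equiv), Et2O/Me2S, −40 → −10 °C; then (CH2O)n, THF, −10 → 23 °C; H2O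
Reagents that add atoms: (trimethylsilyl)methylmagnesium chloride, C[Si](C)(C)C[Mg]Cl; formaldehyde, C=O
Why: Normant carbocupration adds Me3SiCH2 and Cu syn across the alkyne (silylmethyl to the internal carbon) and hydroxymethylation of the alkenylcopper with retention puts CH2OH cis to CH2SiMe3, which fixes the allylsilane geometry.

Step 7
Reactants: 12 (2Z)-3-[(trimethylsilyl)methyl]hex-2-ene-1,6-diol
Product: 13 (4Z)-6-chloro-4-[(trimethylsilyl)methyl]hex-4-en-1-ol
Conditions: NCS, Me2S, CH2Cl2, −25 → 0 °C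
Reagents that add atoms: N-chlorosuccinimide, O=C1CCC(=O)N1Cl
Why: Corey–Kim halogenation converts only the allylic alkoxysulfonium salt into the chloride (SN2, no allylic shift), and the saturated primary alcohol is returned on work-up.

Step 8
Reactants: 13 (4Z)-6-chloro-4-[(trimethylsilyl)methyl]hex-4-en-1-ol
Product: 14 (4Z)-6-chloro-4-[(trimethylsilyl)methyl]hex-4-enal
Conditions: Dess–Martin periodinane, NaHCO3, CH2Cl2, 0 → 23 °C
Reagents that add atoms: none
Why: Dess–Martin oxidation of the primary alcohol under buffered, non-acidic conditions leaves the allylsilane and the allylic chloride untouched.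

Step 9
Reactants: 14 (4Z)-6-chloro-4-[(trimethylsilyl)methyl]hex-4-enal
Product: 15 (2Z,6Z)-1-chloro-7-iodo-3-[(trimethylsilyl)methyl]octa-2,6-diene
Conditions: EtPPh3I, n-BuLi, THF, 23 °C; I2, −78 °C; NaN(SiMe3)2, −20 °C; then 14, −78 → −20 °C
Reagents that add atoms: ethyltriphenylphosphonium iodide, CC[P+](c1ccccc1)(c1ccccc1)c1ccccc1.[I-]; iodine, II
Why: Stork–Zhao-type Wittig olefination with the α-iodo ylide Ph3P=C(I)CH3 gives the (Z)-2-iodoalkene (iodine cis to the chain) under kinetic control, and this geometry later becomes the (Z)-trisubstituted olefin.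

Step 10
Reactants: 15 (2Z,6Z)-1-chloro-7-iodo-3-[(trimethylsilyl)methyl]octa-2,6-diene; 16 dimethyl 3-oxopentanedioate
Product: 17 dimethyl 2-[(2Z,6Z)-7-iodo-3-[(trimethylsilyl)methyl]octa-2,6-dien-1-yl]-3-oxopentanedioate
Conditions: NaH (1.0 equiv), 16 (2 equiv), THF/DMF, 0 °C; then 15, NaI (10 mol%), 23 °C
Reagents that add atoms: none
Why: SN2 C-alkylation of the β-keto ester enolate at the primary allylic chloride proceeds without allylic transposition, so both olefin geometries are kept; the new CH centre is racemic and becomes sp2 in step 11.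

Step 11
Reactants: 17 alkylated keto diester
Product: 19 methyl 4-hydroxy-5-[(2Z,6Z)-7-iodo-3-[(trimethylsilyl)methyl]octa-2,6-dien-1-yl]-2-methyl-6-oxo-6H-pyran-3-carboxylate, via acetylated keto diester 18 (not isolated)
Conditions: MgCl2, pyridine, AcCl, CH2Cl2, 0 → 23 °C; then DBU, PhMe, 80 °C; dil. citric acid
Reagents that add atoms: acetyl chloride, CC(Cl)=O
Why: Magnesium-chelate (Rathke) C-acylation occurs at the unsubstituted CH2, and the resulting 3,5-dioxo ester lactonises through the acetyl enol oxygen onto the distal ester (loss of methanol) to the 4-hydroxy-2-pyranone.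

Step 12
Reactants: 19 hydroxy-2-pyranone
Product: 20 methyl 5-[(2Z,6Z)-7-iodo-3-[(trimethylsilyl)methyl]octa-2,6-dien-1-yl]-6-methoxy-2-methyl-4-oxo-4H-pyran-3-carboxylate
Conditions: MeOTf (1.3 equiv), 2,6-di-tert-butyl-4-methylpyridine, CH2Cl2, 0 → 23 °C; aq. NaHCO3
Reagents that add atoms: methyl trifluoromethanesulfonate, COS(=O)(=O)C(F)(F)F
Why: O-Methylation with a hard methylating agent takes place at the lactone carbonyl oxygen of the neutral 2-pyranone (the 4-OH is hydrogen-bonded to the ester), and proton loss gives the 2-methoxy-4-pyranone; the hindered base protects the allylsilane from acid.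

**Union and endgame**

Step 13
Reactants: 9 epoxy bromide; 20 vinyl iodide
Product: 22 methyl 5-[(2Z,6Z)-9-{(2R,3R)-3-[3-(formyloxy)-3-methylbutyl]-3-methyloxiran-2-yl}-7-methyl-3-[(trimethylsilyl)methyl]nona-2,6-dien-1-yl]-6-methoxy-2-methyl-4-oxo-4H-pyran-3-carboxylate, via alkylzinc bromide 21 (not isolated)
Conditions: 9, activated zinc powder (Rieke Zn), THF, 23 °C; then 20, PdCl2(dppf) (5 mol%), THF/NMP, 23 °C
Reagents that add atoms: none
Why: Zinc insertion into the primary C–Br bond and Negishi sp3–sp2 coupling with the vinyl iodide go with retention of olefin geometry, giving the (Z)-trisubstituted olefin; the organozinc tolerates epoxide, formate, ester and pyranone.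

Step 14
Reactants: 22 epoxy-polyene
Product: 23 methyl 5-{[(1S,4aR,5R,6R,8aS)-5-[3-(formyloxy)-3-methylbutyl]-6-hydroxy-5,8a-dimethyl-2-methylidenedecahydronaphthalen-1-yl]methyl}-6-methoxy-2-methyl-4-oxo-4H-pyran-3-carboxylate
Conditions: MeAlCl2 (3 equiv), CH2Cl2, −78 °C; Et3N, then aq. NaHCO3/Rochelle salt
Reagents that add atoms: none
Why: In a Stork–Eschenmoser-type cation–olefin polycyclisation with Hosomi–Sakurai termination, the (Z)-olefin opens the Lewis-acid-activated (R,R)-epoxide at its tertiary carbon with inversion through a chair (ring A), anti addition across that (Z)-olefin gives the cis ring fusion (4a-H and 8a-CH3 syn), and the allylsilane captures the ring-fusion cation in a chair (ring B) to set C-1 and release the exocyclic methylene; the epoxide fixes C-5 and gives the C-6 hydroxyl cis to 8a-CH3, which steps 15–16 correct.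

Step 15
Reactants: 23 decalinol
Product: 24 methyl 5-{[(1S,4aR,5R,8aS)-5-[3-(formyloxy)-3-methylbutyl]-5,8a-dimethyl-2-methylidene-6-oxodecahydronaphthalen-1-yl]methyl}-6-methoxy-2-methyl-4-oxo-4H-pyran-3-carboxylate
Conditions: Dess–Martin periodinane, NaHCO3, CH2Cl2, 23 °C
Reagents that add atoms: none
Why: Dess–Martin oxidation of the hindered secondary alcohol erases the wrongly set C-6 centre; the ketone has no epimerisable α-stereocentre.

Step 16
Reactants: 24 ketone
Product: 25 methyl 5-{[(1S,4aR,5R,6S,8aS)-5-[3-(formyloxy)-3-methylbutyl]-6-hydroxy-5,8a-dimethyl-2-methylidenedecahydronaphthalen-1-yl]methyl}-6-methoxy-2-methyl-4-oxo-4H-pyran-3-carboxylate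
Conditions: LiBH(s-Bu)3 (1.1 equiv), THF, −78 °C; H2O at −78 °C, non-oxidative work-up
Reagents that add atoms: none
Why: In this hydride reduction the bulky borohydride attacks from the convex face of the cis-decalin (the face of 8a-CH3 and 4a-H), placing the hydroxyl on the concave face cis to the side chain (6S), and it reduces the ketone faster than the esters at −78 °C.

**Compound list**
1 | methyl pent-4-ynoate | C#CCCC(=O)OC | starting material
2 | hex-5-yn-2-one | C#CCCC(C)=O | intermediate (not isolated)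
3 | 2-methylhex-5-yn-2-ol | C#CCCC(C)(C)O | intermediate
4 | dimethyl[(1E)-5-[(dimethylalumanyl)oxy]-2,5-dimethylhex-1-en-1-yl]alumane | C[Al](C)/C=C(\C)CCC(C)(C)O[Al](C)C | intermediate (not isolated)
5 | lithium butyl(dimethyl)[(1E)-5-[(dimethylalumanyl)oxy]-2,5-dimethylhex-1-en-1-yl]aluminate | [Li+].CCCC[Al-](C)(C)/C=C(\C)CCC(C)(C)O[Al](C)C | intermediate (not isolated)
6 | (3E)-4,7-dimethyloct-3-ene-1,7-diol | OCC/C=C(\C)CCC(C)(C)O | intermediate
7 | (5E)-8-bromo-2,5-dimethyloct-5-en-2-ol | BrCC/C=C(\C)CCC(C)(C)O | intermediate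
8 | (5E)-8-bromo-2,5-dimethyloct-5-en-2-yl formate | BrCC/C=C(\C)CCC(C)(C)OC=O | intermediate
9 | 4-[(2R,3R)-3-(2-bromoethyl)-2-methyloxiran-2-yl]-2-methylbutan-2-yl formate | BrCC[C@H]1O[C@]1(C)CCC(C)(C)OC=O | intermediate
10 | pent-4-yn-1-ol | C#CCCCO | starting material
11 | chloromagnesium (4Z)-5-cuprio-4-[(trimethylsilyl)methyl]pent-4-en-1-olate | [Cu]/C=C(\C[Si](C)(C)C)CCCO[Mg]Cl | intermediate (not isolated)
12 | (2Z)-3-[(trimethylsilyl)methyl]hex-2-ene-1,6-diol | OC/C=C(\C[Si](C)(C)C)CCCO | intermediate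
13 | (4Z)-6-chloro-4-[(trimethylsilyl)methyl]hex-4-en-1-ol | ClC/C=C(\C[Si](C)(C)C)CCCO | intermediate
14 | (4Z)-6-chloro-4-[(trimethylsilyl)methyl]hex-4-enal | ClC/C=C(\C[Si](C)(C)C)CCC=O | intermediate
15 | (2Z,6Z)-1-chloro-7-iodo-3-[(trimethylsilyl)methyl]octa-2,6-diene | ClC/C=C(\C[Si](C)(C)C)CC/C=C(\I)C | intermediate
16 | dimethyl 3-oxopentanedioate | COC(=O)CC(=O)CC(=O)OC | starting material
17 | dimethyl 2-[(2Z,6Z)-7-iodo-3-[(trimethylsilyl)methyl]octa-2,6-dien-1-yl]-3-oxopentanedioate | COC(=O)CC(=O)C(C/C=C(\C[Si](C)(C)C)CC/C=C(\I)C)C(=O)OC | intermediate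
18 | dimethyl 2-acetyl-4-[(2Z,6Z)-7-iodo-3-[(trimethylsilyl)methyl]octa-2,6-dien-1-yl]-3-oxopentanedioate | COC(=O)C(C(C)=O)C(=O)C(C/C=C(\C[Si](C)(C)C)CC/C=C(\I)C)C(=O)OC | intermediate (not isolated)
19 | methyl 4-hydroxy-5-[(2Z,6Z)-7-iodo-3-[(trimethylsilyl)methyl]octa-2,6-dien-1-yl]-2-methyl-6-oxo-6H-pyran-3-carboxylate | COC(=O)C1=C(C)OC(=O)C(C/C=C(\C[Si](C)(C)C)CC/C=C(\I)C)=C1O | intermediate
20 | methyl 5-[(2Z,6Z)-7-iodo-3-[(trimethylsilyl)methyl]octa-2,6-dien-1-yl]-6-methoxy-2-methyl-4-oxo-4H-pyran-3-carboxylate | COC(=O)c1c(C)oc(OC)c(C/C=C(\C[Si](C)(C)C)CC/C=C(\I)C)c1=O | intermediate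
21 | bromo{2-[(2R,3R)-3-[3-(formyloxy)-3-methylbutyl]-3-methyloxiran-2-yl]ethyl}zinc | Br[Zn]CC[C@H]1O[C@]1(C)CCC(C)(C)OC=O | intermediate (not isolated)
22 | methyl 5-[(2Z,6Z)-9-{(2R,3R)-3-[3-(formyloxy)-3-methylbutyl]-3-methyloxiran-2-yl}-7-methyl-3-[(trimethylsilyl)methyl]nona-2,6-dien-1-yl]-6-methoxy-2-methyl-4-oxo-4H-pyran-3-carboxylate | COC(=O)c1c(C)oc(OC)c(C/C=C(\C[Si](C)(C)C)CC/C=C(/C)CC[C@H]2O[C@]2(C)CCC(C)(C)OC=O)c1=O | intermediate
23 | methyl 5-{[(1S,4aR,5R,6R,8aS)-5-[3-(formyloxy)-3-methylbutyl]-6-hydroxy-5,8a-dimethyl-2-methylidenedecahydronaphthalen-1-yl]methyl}-6-methoxy-2-methyl-4-oxo-4H-pyran-3-carboxylate | C=C1CC[C@H]2[C@@](C)(CCC(C)(C)OC=O)[C@H](O)CC[C@@]2(C)[C@H]1Cc1c(OC)oc(C)c(C(=O)OC)c1=O | intermediate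
24 | methyl 5-{[(1S,4aR,5R,8aS)-5-[3-(formyloxy)-3-methylbutyl]-5,8a-dimethyl-2-methylidene-6-oxodecahydronaphthalen-1-yl]methyl}-6-methoxy-2-methyl-4-oxo-4H-pyran-3-carboxylate | C=C1CC[C@H]2[C@@](C)(CCC(C)(C)OC=O)C(=O)CC[C@@]2(C)[C@H]1Cc1c(OC)oc(C)c(C(=O)OC)c1=O | intermediate
25 | methyl 5-{[(1S,4aR,5R,6S,8aS)-5-[3-(formyloxy)-3-methylbutyl]-6-hydroxy-5,8a-dimethyl-2-methylidenedecahydronaphthalen-1-yl]methyl}-6-methoxy-2-methyl-4-oxo-4H-pyran-3-carboxylate | C=C1CC[C@H]2[C@@](C)(CCC(C)(C)OC=O)[C@@H](O)CC[C@@]2(C)[C@H]1Cc1c(OC)oc(C)c(C(=O)OC)c1=O | target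

**Totals**
Total step count: 16. Longest linear sequence: 11 steps (10 → 25 through steps 6–12 and 13–16); fragment A (steps 1–5) joins at step 13.

**Three steps most likely to fail**

Step 14 (bicyclisation). A stepwise ring-fusion cation could erode the cis fusion, and the Lewis-basic methoxypyranone may sequester MeAlCl2 or capture the C-2 cation through oxygen. The fallback addresses the pyranone interference only; it sets out from 19 and returns at 23. The pyranone hydroxyl of 19 is silylated (t-BuMe2SiCl, imidazole) to silyloxy-2-pyranone vinyl iodide F3. F3 is coupled with zinc reagent 21 (PdCl2(dppf)) to silyloxy-2-pyranone polyene F4. The epoxide/allylsilane cascade (MeAlCl2, −78 °C) is run on this weaker Lewis base to give silyloxy-pyranone decalinol F5. The silyl group is removed (HF·pyridine, pyridine) to give hydroxy-2-pyranone decalinol F6, and only then is the pyranone O-methylated (MeOTf, 2,6-di-tert-butyl-4-methylpyridine) to reach 23.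

Step 6 (silylmethylcupration of a free alkynol and trapping of the alkenylcopper with formaldehyde). Regiochemistry and the hydroxymethylation are both uncertain. The fallback sets out from 10 and returns at 12. The alkyne is hydroxymethylated (EtMgBr, (CH2O)n) to hex-2-yne-1,6-diol F1. Trans-hydroalumination of the propargylic alcohol with NaAlH2(OCH2CH2OMe)2 followed by I2 gives (2Z)-3-iodohex-2-ene-1,6-diol F2. Kumada coupling with Me3SiCH2MgCl and Pd(PPh3)4 (retention) then delivers 12.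

Step 16 (reduction). The hydride must come from the convex face and must spare the tertiary formate. The fallback sets out from 24 and returns at 25. Excess LiBH(s-Bu)3 reduces both the ketone and the formate to give decalin diol F7. The secondary alcohol is silylated selectively (Et3SiCl, imidazole) to triethylsilyl ether F8. The tertiary alcohol is formylated (HCO2Ac, pyridine) to silyl ether formate F9, and the silyl ether is removed (HF·pyridine) to give 25.

**Further compounds**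
F1 | step 6 | hex-2-yne-1,6-diol | OCC#CCCCO
F2 | step 6 | (2Z)-3-iodohex-2-ene-1,6-diol | OC/C=C(\I)CCCO
F3 | step 14 | methyl 4-[(tert-butyldimethylsilyl)oxy]-5-[(2Z,6Z)-7-iodo-3-[(trimethylsilyl)methyl]octa-2,6-dien-1-yl]-2-methyl-6-oxo-6H-pyran-3-carboxylate | COC(=O)C1=C(C)OC(=O)C(C/C=C(\C[Si](C)(C)C)CC/C=C(\I)C)=C1O[Si](C)(C)C(C)(C)C
F4 | step 14 | methyl 4-[(tert-butyldimethylsilyl)oxy]-5-[(2Z,6Z)-9-{(2R,3R)-3-[3-(formyloxy)-3-methylbutyl]-3-methyloxiran-2-yl}-7-methyl-3-[(trimethylsilyl)methyl]nona-2,6-dien-1-yl]-2-methyl-6-oxo-6H-pyran-3-carboxylate | COC(=O)C1=C(C)OC(=O)C(C/C=C(\C[Si](C)(C)C)CC/C=C(/C)CC[C@H]2O[C@]2(C)CCC(C)(C)OC=O)=C1O[Si](C)(C)C(C)(C)C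
F5 | step 14 | methyl 4-[(tert-butyldimethylsilyl)oxy]-5-{[(1S,4aR,5R,6R,8aS)-5-[3-(formyloxy)-3-methylbutyl]-6-hydroxy-5,8a-dimethyl-2-methylidenedecahydronaphthalen-1-yl]methyl}-2-methyl-6-oxo-6H-pyran-3-carboxylate | C=C1CC[C@H]2[C@@](C)(CCC(C)(C)OC=O)[C@H](O)CC[C@@]2(C)[C@H]1CC1=C(O[Si](C)(C)C(C)(C)C)C(C(=O)OC)=C(C)OC1=O
F6 | step 14 | methyl 5-{[(1S,4aR,5R,6R,8aS)-5-[3-(formyloxy)-3-methylbutyl]-6-hydroxy-5,8a-dimethyl-2-methylidenedecahydronaphthalen-1-yl]methyl}-4-hydroxy-2-methyl-6-oxo-6H-pyran-3-carboxylate | C=C1CC[C@H]2[C@@](C)(CCC(C)(C)OC=O)[C@H](O)CC[C@@]2(C)[C@H]1CC1=C(O)C(C(=O)OC)=C(C)OC1=O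
F7 | step 16 | methyl 5-{[(1S,4aR,5R,6S,8aS)-6-hydroxy-5-(3-hydroxy-3-methylbutyl)-5,8a-dimethyl-2-methylidenedecahydronaphthalen-1-yl]methyl}-6-methoxy-2-methyl-4-oxo-4H-pyran-3-carboxylate | C=C1CC[C@H]2[C@@](C)(CCC(C)(C)O)[C@@H](O)CC[C@@]2(C)[C@H]1Cc1c(OC)oc(C)c(C(=O)OC)c1=O
F8 | step 16 | methyl 5-{[(1S,4aR,5R,6S,8aS)-5-(3-hydroxy-3-methylbutyl)-5,8a-dimethyl-2-methylidene-6-[(triethylsilyl)oxy]decahydronaphthalen-1-yl]methyl}-6-methoxy-2-methyl-4-oxo-4H-pyran-3-carboxylate | C=C1CC[C@H]2[C@@](C)(CCC(C)(C)O)[C@@H](O[Si](CC)(CC)CC)CC[C@@]2(C)[C@H]1Cc1c(OC)oc(C)c(C(=O)OC)c1=O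
F9 | step 16 | methyl 5-{[(1S,4aR,5R,6S,8aS)-5-[3-(formyloxy)-3-methylbutyl]-5,8a-dimethyl-2-methylidene-6-[(triethylsilyl)oxy]decahydronaphthalen-1-yl]methyl}-6-methoxy-2-methyl-4-oxo-4H-pyran-3-carboxylate | C=C1CC[C@H]2[C@@](C)(CCC(C)(C)OC=O)[C@@H](O[Si](CC)(CC)CC)CC[C@@]2(C)[C@H]1Cc1c(OC)oc(C)c(C(=O)OC)c1=O
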